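The readings are calculated with made-up constants; the scatter is artificial.

I began with the easy step: laying out what the earlier runs show.

| flask | substrate | reagent | remark | time |
|---|---|---|---|---|
| autumn | 8 mM | 49 mM | run made earlier |  |
| spring | 8 mM | 65 mM | run made earlier |  |
| Wednesday's | 8.0 mM | 32.6 mM |  | 20 d |
| Tuesday's | 15 mM | 32.6 mM |  | 20 d |
| Monday's | 30 mM | 32.6 mM |  | 20 d |
| Friday's | 60 mM | 32.6 mM |  | 20 d |

| run | time / d | target / % | substrate / % |
|---|---|---|---|
| autumn | 0.417 | 1.2 | 19.4 |
| autumn | 1.04 | 6.2 | 3.3 |
| autumn | 2.08 | 12.6 | 0.7 |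
| autumn | 3.00 | 18.8 | 0.2 |
| autumn | 4.00 | 23.3 | 0 |
| autumn | 6.00 | 31.7 | 0.3 |
| autumn | 8.00 | 37.7 | 0 |
| spring | 0.417 | 1.6 | 12.3 |
| spring | 1.04 | 7.0 | 1.5 |
| spring | 2.08 | 16.4 | 0.3 |
| spring | 3.00 | 22.8 | 0 |
| spring | 4.00 | 28.6 | 0 |
| spring | 6.00 | 37.9 | 0 |
| spring | 8.00 | 43.5 | 0.2 |

(scatter of a reading: 0.3 percentage points)

- [target] at the end for Wednesday's, Tuesday's, Monday's, Friday's, in this order
- how the row runs (rises, then falls / falls all the way / falls, then rises / hardly changes / rises all the way)

- "hardly changes" means that all values lie within two and a half points (for a concentration: within two and a half percent of the largest)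

1. I compared autumn and spring. Their reagent charges stood in the ratio 1.33, and substrate's logarithmic fall at the first reading in the ratio 1.28, so I took it that reagent entered the first step.

2. Target at 2.08 d read in the ratio 1.30, though substrate was down to 0.7% and 0.3%. So I counted a second reagent, 2 per target.

3. I folded the charges into one number. Monday's flask stands at 1.84, and this is the demand: 2 times the substrate charge over the reagent charge, the share of reagent that the whole substrate charge asks for. Wednesday's has 0.491, Tuesday's 0.920, Friday's 3.68.

4. I solved both ends. Below demand 1, substrate is the limiting reagent and target's ceiling is the whole charge. Above it, the first step takes its reagent and the remainder gives a ceiling of 2 over demand, minus 1: 8.67% of Monday's charge, and −45.7%, so nil, for Friday's. The ends join at demand 1, so I expected a rise, then a fall.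

5. One number was not enough: autumn had 37.7% target at 8.00 d, short of its ceiling, the whole charge. Autumn's early target gave a reading of pace, 1.03 as a pseudo-first-order exponent at the reagent charge over 20 d. A second-order balance then gave me target as fractions of the charge of 50.5%, 36.7% and 5.21% for Wednesday's, Tuesday's and Monday's, and nil for Friday's.

6. The forecast said 3.5 mM, 4.9 mM, 1.3 mM, 0.4 mM, rises, then falls: “Reagent starvation makes the row rise, then fall.” Its first three values stood below mine, which were 4.04 mM, 5.50 mM and 1.56 mM.

The flasks gave 3.72 mM, 5.56 mM, 4.28 mM, 0.548 mM: the row rises, then falls, turning at 19 mM, a demand of 1.18.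

    substrate + reagent ⇌ intermediate A (K = 61.0 M⁻¹, k = 4.70 M⁻¹ h⁻¹)
    substrate → intermediate B (k = 0.0110 h⁻¹)
    reagent + intermediate B → side product (k = 0.110 M⁻¹ h⁻¹)
    intermediate A → intermediate C (k = 0.270 h⁻¹)
    reagent + intermediate C → target (k = 0.150 M⁻¹ h⁻¹)
    reagent + intermediate C ⇌ intermediate D (K = 10.0 M⁻¹, k = 6.60 M⁻¹ h⁻¹)
    2 reagent → self-condensation product (k = 0.0870 M⁻¹ h⁻¹)

At 20.0 d, Monday's flask held 14.3% target, above its ceiling, beside 16.1% intermediate B. At 20.0 d, Friday's flask, at demand 3.68, held 0.913% target and 47.2% intermediate B.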